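## Retrosynthetic overview
1. The target comes from an epoxy diol by double angeloylation. The 3,4-oxirane comes from a ring 3-ene-1,2-diol by hydroxyl-directed epoxidation of the ring olefin, as in the biosynthesis; it is the last ring made.
2. The 3-ene-1,2-diol comes from a bicyclic 2,3-epoxy-1-ol by a titanium-delivered oxirane-to-allylic-alcohol transposition. O-2 is kept and the olefin moves to C3=C4.
3. The six-membered ring comes from an acyclic (6E)-farnesane 2,3-epoxy aldehyde. The C1 electrophile closes onto the 6,7-olefin (C1–C6 bond) with loss of H-14. This is the farnesyl → bisabolyl → β-bisabolene sequence run as a chelated carbonyl-ene reaction, and it sets C1 and C6.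
4. The epoxy aldehyde comes from a racemic 1,8-diol, in which one Sharpless epoxidation sets C2 and C3 and resolves C8. The C15 chain is neryl acetate (C10, oxidised at C8) plus prenyl chloride (C5).
5. Ring order: sacrificial 2,3-oxirane (acyclic stage), then the carbocycle, then the 3,4-oxirane.

Assumption: farnesane/bisabolane numbering is used throughout (C1 = former CH2OAc carbon of neryl acetate, C15 = methyl on C3, C14 = methyl or methylene on C7), and angelic acid is taken as a purchasable reagent.

## Route

Step 1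
Reactants: 1 neryl acetate; 2 selenium dioxide
Product: 3 (2Z,6E)-3,7-dimethyl-8-oxoocta-2,6-dien-1-yl acetate
Conditions: SeO2 (1.1 equiv), EtOH, reflux
Reagents that add atoms: selenium dioxide O=[Se]=O
Why: Riley allylic oxidation (ene reaction then [2,3]-shift) attacks the electron-richer terminal olefin at the methyl group trans to the chain, which gives the 6E enal and leaves the acetate-deactivated 2Z olefin untouched.

Step 2
Reactants: 3 (2Z,6E)-8-oxoneryl acetate; 4 prenyl chloride
Product: 7 racemic (2Z,6E)-3,7,11-trimethyldodeca-2,6,10-triene-1,8-diol, via prenylbarium chloride 5 (not isolated), via racemic 8-hydroxyfarnesyl acetate 6 (not isolated)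
Conditions: BaI2, lithium biphenylide, THF, 23 °C (active zerovalent barium); 4, −78 °C; 3, −78 °C; then MeOH, −78 → 23 °C; aq NH4Cl
Reagents that add atoms: prenyl chloride CC(C)=CCCl
Why: Allylbarium addition goes 1,2 and through the unsubstituted α-carbon, so the linear prenyl carbinol forms instead of the reverse-prenyl isomer, C8 is left racemic on purpose, and the barium methoxide released by the methanol quench removes the primary acetate by Zemplén-type transesterification.

Step 3
Reactants: 7 racemic 1,8-diol; 8 tert-butyl hydroperoxide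
Product: 9 (2R,3S,6E,8S)-2,3-epoxy-3,7,11-trimethyldodeca-6,10-diene-1,8-diol
Conditions: Ti(OiPr)4 (0.2 equiv), D-(−)-DIPT (0.26 equiv), 8 (1.55 equiv), 4 Å MS, CH2Cl2, −20 °C (maximum yield 50%)
Reagents that add atoms: tert-butyl hydroperoxide CC(C)(C)OO
Why: Sharpless asymmetric epoxidation and Sharpless kinetic resolution run in one flask, since D-(−)-DIPT gives the (2R,3S)-oxirane from the 2Z allylic alcohol and also epoxidises the 6,7-olefin of the fast-reacting (8R)-carbinol while the (8S)-carbinol reacts slowly, so only the (2R,3S,8S)-monoepoxide survives and is separated from the more polar bis-epoxide.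

Step 4
Reactants: 9 epoxy diol; 10 acetic anhydride
Product: 12 (2S,3S,6E,8S)-8-acetoxy-2,3-epoxy-3,7,11-trimethyldodeca-6,10-dienal, via 8-hydroxy epoxy aldehyde 11 (not isolated)
Conditions: TEMPO (0.1 equiv), PhI(OAc)2 (1.1 equiv), CH2Cl2, 0 → 23 °C; then 10, pyridine, DMAP (cat.), 0 °C
Reagents that add atoms: acetic anhydride CC(=O)OC(C)=O
Why: The oxoammonium (TEMPO) oxidation is sterically selective for the primary carbinol over the hindered secondary allylic C8 alcohol, which is then acetylated in the same flask with no stereocentre touched (the C2 descriptor changes only through CIP priorities).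

Step 5
Reactants: 12 acetoxy epoxy aldehyde
Product: 13 (1R,2R,3S,6S,8S)-8-acetoxy-2,3-epoxybisabola-7(14),10-dien-1-ol (OH + oxirane O + side chain all cis)
Conditions: Me2AlCl (3 equiv), CH2Cl2 (0.01 M), −78 °C; aq potassium sodium tartrate
Reagents that add atoms: none
Why: Proposed new method: one Me2AlCl parks on the acetate and two form a cationic Me2Al chelate between the formyl and oxirane oxygens, so the 6,7-olefin attacks C1 on the face that places O-1 cis to the oxirane, and in the half-chair with the side chain equatorial only the C14 methyl (cis to C5 in the 6E olefin; the C8–H is deactivated by its acetoxy group) can reach the pseudoaxial oxygen, which gives the 7(14)-methylene and the 1,6-cis relationship together; the closest known reaction types are the Me2AlCl- or ZnBr2-promoted type 1 intramolecular carbonyl-ene (Prins) cyclisation of citronellal-type aldehydes and chelation-controlled additions to 2,3-epoxy carbonyl compounds.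

Step 6
Reactants: 13 bicyclic epoxy alcohol; 8 tert-butyl hydroperoxide
Product: 15 (1R,2R,3R,4S,6S,8S)-8-acetoxy-3,4-epoxybisabola-7(14),10-diene-1,2-diol (both OH + oxirane O + side chain all cis), via 3-ene-1,2-diol 14 (not isolated)
Conditions: Ti(OiPr)4 (1.5 equiv), CH2Cl2, 23 °C; then 8 (1.5 equiv), −20 °C; 10% aq tartaric acid
Reagents that add atoms: tert-butyl hydroperoxide CC(C)(C)OO
Why: Proposed new method: Ti(OiPr)4 binds O-1 as an alkoxide together with the cis oxirane oxygen, weakens the tertiary C3–O bond and passes an isopropoxide ligand to the C4 hydrogen on the same side of the oxirane plane as C1 (the C15 methyl lies on the far side), which gives the endocyclic 3-ene-1,2-diol with O-2 retained, and the same titanium alkoxide then delivers TBHP oxygen to the 3,4-olefin from the face of O-2 and O-1, setting C3 and C4 while the unactivated prenyl and acetate-deactivated methylene olefins stay intact; the closest known reaction types are the Ti(OiPr)4-promoted rearrangement of 2,3-epoxy alcohols with a tertiary C3 to ene-diols and the Ti(OiPr)4/TBHP hydroxyl-directed epoxidation of cyclohexenols.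

Step 7
Reactants: 15 epoxy diol; 16 angelic acid
Product: 18 target (1R,2R,3S,4S,6S,8S)-8-acetoxy-1,2-bis(angeloyloxy)-3,4-epoxybisabola-7(14),10-diene, via angelic 2,4,6-trichlorobenzoic anhydride 17 (not isolated)
Conditions: 16 (5 equiv), 2,4,6-trichlorobenzoyl chloride (5 equiv), Et3N (excess), toluene, 23 °C, filter; then 15, 80 °C
Reagents that add atoms: angelic acid C/C=C(/C)C(=O)O
Why: Yamaguchi-type mixed-anhydride acylation without DMAP transfers the angeloyl group to both secondary alcohols with retention at C1 and C2 and avoids the conjugate addition–elimination that turns angelates into tiglates.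

## Compound list
1 | neryl acetate, (2Z)-3,7-dimethylocta-2,6-dien-1-yl acetate | CC(C)=CCC/C(C)=C\COC(C)=O | starting material
2 | selenium dioxide | O=[Se]=O | starting material
3 | (2Z,6E)-3,7-dimethyl-8-oxoocta-2,6-dien-1-yl acetate | O=C/C(C)=C/CC/C(C)=C\COC(C)=O | intermediate
4 | prenyl chloride, 1-chloro-3-methylbut-2-ene | CC(C)=CCCl | starting material
5 | prenylbarium chloride | CC(C)=CC[Ba]Cl | intermediate
6 | racemic (2Z,6E)-8-hydroxy-3,7,11-trimethyldodeca-2,6,10-trien-1-yl acetate | CC(C)=CCC(O)/C(C)=C/CC/C(C)=C\COC(C)=O | intermediate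
7 | racemic (2Z,6E)-3,7,11-trimethyldodeca-2,6,10-triene-1,8-diol | CC(C)=CCC(O)/C(C)=C/CC/C(C)=C\CO | intermediate
8 | tert-butyl hydroperoxide | CC(C)(C)OO | starting material
9 | (2R,3S,6E,8S)-2,3-epoxy-3,7,11-trimethyldodeca-6,10-diene-1,8-diol | OC[C@H]1O[C@@]1(C)CC/C=C(C)/[C@@H](O)CC=C(C)C | intermediate
10 | acetic anhydride | CC(=O)OC(C)=O | starting material
11 | (2S,3S,6E,8S)-2,3-epoxy-8-hydroxy-3,7,11-trimethyldodeca-6,10-dienal | O=C[C@H]1O[C@@]1(C)CC/C=C(C)/[C@@H](O)CC=C(C)C | intermediate
12 | (2S,3S,6E,8S)-8-acetoxy-2,3-epoxy-3,7,11-trimethyldodeca-6,10-dienal | O=C[C@H]1O[C@@]1(C)CC/C=C(C)/[C@@H](OC(C)=O)CC=C(C)C | intermediate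
13 | (1R,2R,3S,6S,8S)-8-acetoxy-2,3-epoxybisabola-7(14),10-dien-1-ol | C=C([C@H](CC=C(C)C)OC(C)=O)[C@@H]1CC[C@]2(C)O[C@@H]2[C@@H]1O | intermediate
14 | (1R,2S,6S,8S)-8-acetoxybisabola-3,7(14),10-triene-1,2-diol | C=C([C@H](CC=C(C)C)OC(C)=O)[C@@H]1CC=C(C)[C@H](O)[C@@H]1O | intermediate
15 | (1R,2R,3R,4S,6S,8S)-8-acetoxy-3,4-epoxybisabola-7(14),10-diene-1,2-diol | C=C([C@H](CC=C(C)C)OC(C)=O)[C@@H]1C[C@@H]2O[C@]2(C)[C@H](O)[C@@H]1O | intermediate
16 | angelic acid, (Z)-2-methylbut-2-enoic acid | C/C=C(/C)C(=O)O | starting material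
17 | angelic 2,4,6-trichlorobenzoic anhydride | C/C=C(/C)C(=O)OC(=O)c1c(Cl)cc(Cl)cc1Cl | intermediate
18 | CNP0188566.2, (1R,2R,3S,4S,6S,8S)-8-acetoxy-1,2-bis(angeloyloxy)-3,4-epoxybisabola-7(14),10-diene | C=C([C@H](CC=C(C)C)OC(C)=O)[C@@H]1C[C@@H]2O[C@]2(C)[C@H](OC(=O)/C(C)=C\C)[C@@H]1OC(=O)/C(C)=C\C | target

## Step count and risks
Total step count: 7 (steps 2, 4 and 6 are telescoped two-operation steps; no protecting groups).
Longest linear sequence: 7 (1 → 18).

**Step 5 (ring closure).**
- A non-chelated, dipole-opposed transition state would put O-1 and the side chain trans to the oxirane.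
- The activated tertiary oxirane could undergo a formyl shift or chloride opening.

The fallback sets out from 7 and comes back at 13. It keeps the 2Z olefin and closes the ring at the enal stage under catalyst control.
- Aerobic oxidation of the primary allylic alcohol of 7 (Cu(MeCN)4OTf, 2,2'-bipyridine, TEMPO, N-methylimidazole, air, MeCN) gives racemic (2Z,6E)-8-hydroxyfarnesal F1.
- Sharpless kinetic resolution (Ti(OiPr)4, D-(−)-DIPT, 0.6 equiv TBHP, −20 °C) leaves (8S)-8-hydroxyfarnesal F2.
- Ac2O/pyridine gives (8S)-8-acetoxyfarnesal F3.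
- A confined chiral imino-imidodiphosphate Brønsted acid protonates the enal to a 1-hydroxy-farnesyl cation. The enantiomer used is the one that turns neral into (1R,6S)-trans-isopiperitenol. Cyclisation with loss of H-14 gives the 1,6-trans allylic alcohol F4.
- Dess–Martin periodinane gives the enone F5.
- Lithium tri-sec-butylborohydride at −78 °C attacks anti to the side chain and gives the 1,6-cis allylic alcohol F6.
- VO(acac)2/TBHP epoxidises the 2,3-olefin syn to O-1 and delivers 13.

**Step 6 (transposition and epoxidation in one flask).**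
- Proton loss from C15 would give the exocyclic olefin.
- Isopropoxide could open the oxirane at C3.
- The titanium alkoxide could transesterify the C8 acetate.

The fallback sets out from 13 and comes back at 14. It replaces the syn-elimination by hydration and anti-dehydration.
- Dilute HClO4 in THF/water opens the oxirane at tertiary C3 with inversion and gives the 1,2,3-triol F7.
- 2,2-Dimethoxypropane/PPTS ties up the cis-1,2-diol as the acetonide F8.
- SOCl2/pyridine eliminates the tertiary alcohol through the antiperiplanar C4 hydrogen (C2–H is syn and cannot compete) and gives the 3-ene acetonide F9.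
- 80% aqueous AcOH releases 14, which is isolated and epoxidised separately with VO(acac)2/TBHP to give 15.

**Step 7 (double angeloylation).**
- The second acylation of the hindered cis-diol may stall.
- Forcing conditions may isomerise Z to E.

The fallback sets out from 15 and comes back at 18. It builds the angelate double bonds on the molecule.
- DCC/DMAP esterification with the unhindered, non-isomerisable 2-[bis(2,2,2-trifluoroethoxy)phosphoryl]propanoic acid gives the bis(phosphonopropanoate) F10.
- A double Still–Gennari olefination (KN(SiMe3)2, 18-crown-6, acetaldehyde, THF, −78 °C) forms both Z-2-methylbut-2-enoates and gives 18.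

## Further compounds
F1 | step 5 | racemic (2Z,6E)-8-hydroxy-3,7,11-trimethyldodeca-2,6,10-trienal | CC(C)=CCC(O)/C(C)=C/CC/C(C)=C\C=O
F2 | step 5 | (2Z,6E,8S)-8-hydroxy-3,7,11-trimethyldodeca-2,6,10-trienal | CC(C)=CC[C@H](O)/C(C)=C/CC/C(C)=C\C=O
F3 | step 5 | (2Z,6E,8S)-8-acetoxy-3,7,11-trimethyldodeca-2,6,10-trienal | CC(C)=CC[C@H](OC(C)=O)/C(C)=C/CC/C(C)=C\C=O
F4 | step 5 | (1R,6S,8S)-8-acetoxybisabola-2,7(14),10-trien-1-ol (1,6-trans) | C=C([C@H](CC=C(C)C)OC(C)=O)[C@@H]1CCC(C)=C[C@H]1O
F5 | step 5 | (6S,8S)-8-acetoxybisabola-2,7(14),10-trien-1-one | C=C([C@H](CC=C(C)C)OC(C)=O)[C@@H]1CCC(C)=CC1=O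
F6 | step 5 | (1S,6S,8S)-8-acetoxybisabola-2,7(14),10-trien-1-ol (1,6-cis) | C=C([C@H](CC=C(C)C)OC(C)=O)[C@@H]1CCC(C)=C[C@@H]1O
F7 | step 6 | (1R,2R,3R,6S,8S)-8-acetoxybisabola-7(14),10-diene-1,2,3-triol | C=C([C@H](CC=C(C)C)OC(C)=O)[C@@H]1CC[C@@](C)(O)[C@H](O)[C@@H]1O
F8 | step 6 | 1,2-O-isopropylidene acetal of F7 | C=C([C@H](CC=C(C)C)OC(C)=O)[C@@H]1CC[C@@](C)(O)[C@@H]2OC(C)(C)O[C@H]12
F9 | step 6 | 1,2-O-isopropylidene acetal of 14 | C=C([C@H](CC=C(C)C)OC(C)=O)[C@@H]1CC=C(C)[C@@H]2OC(C)(C)O[C@H]12
F10 | step 7 | 1,2-bis{2-[bis(2,2,2-trifluoroethoxy)phosphoryl]propanoate} of 15 | C=C([C@H](CC=C(C)C)OC(C)=O)[C@@H]1C[C@@H]2O[C@]2(C)[C@H](OC(=O)C(C)P(=O)(OCC(F)(F)F)OCC(F)(F)F)[C@@H]1OC(=O)C(C)P(=O)(OCC(F)(F)F)OCC(F)(F)F
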